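- We have 3 ratios of other capture product to target to give for the flask, so we draw one curve through 12 s, 4.0 min and 1.0 h.

| flask | substrate | second nucleophile | capture agent | solid first nucleophile | remark | time |
|---|---|---|---|---|---|---|
| Friday's | 0.20 mM | 0.22 mM | 0.0027 mM | 0.80 mM | run made earlier |  |
| Tuesday's | 0.20 mM | 0.22 mM | 0.0060 mM | 0.80 mM | run made earlier |  |
| Sunday's | 0.20 mM | 0.11 mM | 0.0040 mM | 0.80 mM | run made earlier |  |
| flask | 0.20 mM | 0.220 mM | 0.00400 mM | 0.800 mM |  | 1.0 h |

- Friday's (time / min: other capture product / %, target / %): 3.00: 43.1, 42.7; 10.0: 48.5, 47.8; 15.0: 47.0, 50.3; 25.0: 46.6, 50.3; 40.0: 46.4, 50.0; 50.0: 45.5, 50.6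
- Tuesday's (time / min: other capture product / %, target / %): 3.00: 43.3, 44.1; 10.0: 45.4, 49.4; 15.0: 48.0, 49.9; 25.0: 48.4, 49.9; 40.0: 47.9, 51.6; 50.0: 46.2, 50.0
- Sunday's (time / min: other capture product / %, target / %): 10.0: 27.3, 66.2; 20.0: 27.2, 65.0; 30.0: 30.7, 68.1; 40.0: 29.2, 66.9; 50.0: 30.1, 65.4

(readings scatter by 1 percentage point)

- ratio of other capture product to target at 12 s
- ratio of other capture product to target at 4.0 min
- ratio of other capture product to target at 1.0 h

- at the start none of the solid first nucleophile is in solution
- a reading or a percentage of target counts all its forms, free or not

- The flask's curve starts high: at the start no first nucleophile is in solution, while [second nucleophile] stands at 0.220 mM.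
- It crosses 1 early: the ratio reads 1.01 in Friday's run and 0.982 in Tuesday's, both at 3.00 min, so within the scatter those two runs cross near that time.
- The knee follows: in Friday's run the two products together read 96.3% of the substrate at 10.0 min, and the ratio then levels off, reading 0.926 at 25.0 min.
- To carry the level to other charges, we suppose that dissolved first nucleophile holds steady, so that each mM of target goes with a fixed fall in the logarithm of [second nucleophile].
- That fall per mM of target is our spending ratio, a kind of selectivity factor: Friday's run at 25.0 min gives 5.48 /mM, taking what is left as the charge minus the other capture product.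
- Sunday's run, with 0.11 mM of second nucleophile and 0.0040 mM of capture agent, reads 5.66 /mM at 40.0 min, close to Friday's reading.
- The flask has Friday's charges apart from the capture agent, and that agent's change between Friday's and Tuesday's runs shows nothing beyond the scatter, so we expect Friday's level late and a ratio just under 1 at 4.0 min.
- The forecast gives 3, 0.98 and 0.93, reasoning that “Halving the second nucleophile roughly halves the ratio”.
- The flask gives 2.79, 0.968 and 0.941, within the margins on all 3.

    substrate → open intermediate (k = 0.0120 /s)
    first nucleophile + open intermediate → target (k = 1800 /M/s)
    second nucleophile + open intermediate → other capture product (k = 1400 /M/s)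
    open intermediate → solvolysis product (k = 0.0150 /s)
    open intermediate + capture agent → trapped intermediate (k = 630 /M/s)
    crystals ⇌ target, rate k6*(cs6 - [target]) while solid is left; crystals form when [target] > cs6 (solubility = 0.0940 mM, k = 0.420 /s)
    solid first nucleophile ⇌ first nucleophile, rate k7*(cs7 - [first nucleophile]) while solid is left; crystals form when [first nucleophile] > cs7 (solubility = 0.170 mM, k = 0.0700 /s)

- So the flask opens with other capture product ahead, and its ratio is level by 1.0 h. Then its second nucleophile stands at 57.4% of charge, for which the spending ratio gives 0.101 mM of target, and the flask holds 0.0995 mM, crystals counted in. The neighbouring flask with 0.37 mM of second nucleophile keeps 67.0% of its charge at that time, for which the same reckoning gives 0.0731 mM of target, and it holds 0.0729 mM. Its ratio at 1.0 h is 1.68, with other capture product at 61.1%.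

The readings stem from a simulated flask for an exercise; noise was put on by code.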